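(The earlier runs and the new flask were computed on assumed constants.)

The green run holds more free base than the violet run (5.4 equiv against 2.5 equiv), yet I read nearly the same electrophile curve in both, so I build my estimate from their shared clocks.

| setting | violet | green | Saturday's | Friday's | Monday's |
|---|---|---|---|---|---|
| electrophile | 5.0 × 10⁻⁴ M | 5.0 × 10⁻⁴ M | 5.0 × 10⁻⁴ M | 5.0 × 10⁻⁴ M | 5.0 × 10⁻⁴ M |
| nucleophile | 2 equiv | 2 equiv | 2.00 equiv | 2.00 equiv | 2.00 equiv |
| free base | 2.5 equiv | 5.4 equiv | 2.00 equiv | 3.00 equiv | 4.50 equiv |
| protic impurity | 0.15 mM | 0.15 mM | 0.150 mM | 0.150 mM | 0.150 mM |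
| scavenger | 1.5 equiv | 1.5 equiv | 1.50 equiv | 1.50 equiv | 1.50 equiv |
| remark | run made earlier | run made earlier |  |  |  |
| time |  |  | 2.5 min | 2.5 min | 2.5 min |

| run | time / s | electrophile / % | target / % |
|---|---|---|---|
| violet | 10.0 | 57 | 22 |
| violet | 12.0 | 54 | 22 |
| violet | 20.0 | 42 | 34 |
| violet | 30.0 | 30 | 44 |
| violet | 50.0 | 18 | 49 |
| violet | 60.0 | 17 | 54 |
| violet | 120 | 8 | 64 |
| green | 10.0 | 57 | 20 |
| green | 15.0 | 50 | 27 |
| green | 30.0 | 33 | 43 |
| green | 50.0 | 22 | 49 |
| green | 60.0 | 18 | 59 |
| green | 80.0 | 12 | 59 |
| green | 120 | 4 | 63 |

(each reading ± 2 percentage points)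

* part of the electrophile that has reacted at the end, Saturday's
* part of the electrophile that has reacted at the end, Friday's
* part of the electrophile that has reacted at the end, Monday's
* what raising the equivalents of free base from its lowest to its highest value here does to the part of the electrophile that has reacted (changes below 5 percentage points count as none) (it rises / it falls / no change)



1. First rung: both runs read 57 % electrophile at 10.0 s. If that first loss were exponential, its half-life would be 12.3 s. The violet run already has 21.0 % of the charge in neither electrophile nor target, and that gap reaches 28.0 % by 120 s. The protic impurity's charge equals 30.0 % of the electrophile.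

2. Next rung: the mean [electrophile] of the two runs falls from 31.5 % at 30.0 s to 6.00 % at 120 s. Treating this stretch as pseudo-first-order gives the tail half-life, the time in which the late electrophile halves: 37.6 s. This is slower than the first rung.

3. In these readings I see no clock that belongs to free base. At 30.0 s, violet and green read 30 % and 33 %; at 120 s, 8 % and 4 %. Green reads more than violet at the first of these times and less at the second, so I expect no trend, though Saturday's holds less free base than either run.

4. Last rung: the asked 2.5 min lies 0.798 tail half-lives past the last reading. My reckoning therefore leaves 3.45 % electrophile, or 96.5 % reacted, in each flask.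

5. The forecast differs from my single figure: it gives 96 %, 97 % and 97 %, with no change. Its ground: “The electrophile curves for 2.5 and 5.4 equiv of base agree within the 2-point reading error”.

6. The flasks give 95.2 %, 95.3 % and 95.5 %, a change of 0.34 percentage points: no change. The forecast holds. Where I expected 3.45 % electrophile, Saturday's has 4.80 %.

    acid set free + target → side product (k = 260 /M/s)
    electrophile + acid set free ⇌ idle adduct, settled at all times (K = 1.20 × 10⁵ /M)
    electrophile + nucleophile → acid set free + target (k = 33.0 /M/s)
    nucleophile + acid set free ⇌ protonated nucleophile, settled at all times (K = 5.50 × 10⁶ /M)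
    acid set free + scavenger → scavenged by-product (k = 400 /M/s)
    acid set free + free base ⇌ salt of the base (K = 1.80 × 10⁶ /M, k = 3100 /M/s)
    electrophile + protic impurity → quenched substrate (k = 320 /M/s)

7. In Saturday's as charged, the impurity path's half-life of 0.24 min is shorter than the nucleophile path's 0.35 min. At 0.323 min, however, the nucleophile path uses electrophile 3.2 times as fast as the impurity path, and at 2.5 min Saturday's holds 65.1 % target and 29.8 % quenched substrate, with 0.658 % of the impurity's charge left.

8. For Saturday's flask read at 1.5 min, I step back from 120 s with the same 37.6 s and expect 10.4 % electrophile. The computed flask holds 10.9 %.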